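## Analysis of the target

The target is tricyclic: a cyclohexane (ring A) and a cyclopentanone (ring B) form a hydrindane, and a nine-membered nitrogen ring (ring C) runs from the ring B carbon next to the ketone to the quaternary ring-fusion carbon. Numbering used throughout: C1 (CH–OAc), C2, C3 (C(CH3)OAc), C4, C5 (ring-fusion CH), C6, C7 (C=O), C8 (alkylidene carbon of ring B), C9 (=CH), C10, C11, N, C12, C13, C14, C15 (quaternary carbon); ring A is C1–C5 plus C15, ring B is C5–C8 plus C15, ring C is C8–C15 through N. All four stereocentres (C1, C3, C5, C15) lie on ring A and all are S in this numbering. The C5 hydrogen and the C14 chain are cis (cis-fused hydrindane), both acetoxy groups lie on the opposite face (the face from which ring B is attached), and the C3 methyl group lies on the chain face. The C8=C9 bond is E, which is the cis-in-ring geometry of ring C. Sensitive groups are the exocyclic enone (a Michael acceptor), the tertiary acetate (prone to elimination), and the nitrogen, which in basic form can add across the ring to the C7 ketone. The difficulty lies in a quaternary carbon shared by three rings, a tertiary carbinol stereocentre 1,4 to it, the medium ring, and an alkene that points its chain toward the quaternary carbon. The strategy rests on the position of C15 in ring A between C1 and C5: it is C2 of a 2,2-disubstituted cyclohexane-1,3-dione whose carbonyl carbons become C1 and C5, whose methyl-bearing carbon is C3, and whose two substituents are an acetonyl group (C8, C7, C6) and an allyl group (C14, C13, C12).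

## Retrosynthetic reasoning

**29 to 27 (C8=C9).** The alkene is made last, by loss of water from hydroxy ketone 27 through mesylate 28. The enone would not survive the thiolate and amine chemistry that comes before. Its geometry also cannot be controlled in an open chain, where an alkylidene next to a quaternary carbon prefers to point toward the carbonyl. Inside ring C the chain is tied back to C15, so elimination should give the cis-in-ring, E, alkene.

**27 to 24 (N–CHO, C9–O).** The formyl group is removed to the secondary amine 25, which is carried masked as sulfonamide 24. The amine is acylated in the flask in which it is released, to formamide 26, because as a free base it can add to the C7 ketone across the ring. The C9 oxygen stays silylated until 26 so that no base meets a free β-hydroxy ketone.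

**24 to 23 (N–C11, ring C).** Ring C is opened at nitrogen. Alkylation of an acidic sulfonamide N–H by an activated primary alcohol is the most dependable closure of nine-membered azacycles, and cutting here leaves every C–C bond of ring C to intermolecular chemistry. The forward reaction must run under neutral conditions and at high dilution.

**23 to 20 and 21 (N–C12).** The second C–N bond is the intermolecular version of the same reaction, with sulfonamide 21 as the nitrogen source. It is placed after the hydrogenation, which a nitroarene would not survive. The two primary oxygens are distinguished without extra steps: C12 is a free alcohol in 20 while C11 is still silylated in 22.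

**20 to 19 (C5–H).** The ring-fusion hydrogen is added by hydrogenation of the ring B enone. This must set C5 with hydrogen on the face of the C14 chain.

**19 to 17 (C12–O).** The primary alcohol comes from the allyl group by anti-Markovnikov hydroboration and oxidation. It is done before the hydrogenation, which would saturate the allyl group, and after the aldol step, so that the new hydroxyl needs no protecting group.

**17 to 14 and 15 (C8–C9).** Three carbons of ring C are attached by an aldol addition of aldehyde 15 to the α′ carbon of the ring B enone of 14. The bond is cut here because the enone leaves C8 as the only enolisable position; after hydrogenation C6 and C8 would compete. The aldol gives oxygen at C9 for the final elimination and at C11 for the ring closure.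

**14 to 10 (C1–O, C3–O).** The secondary acetate comes from the C1 ketone of 12 by reduction to diol 13. The tertiary acetate comes from the ring A enone of 10 by conjugate borylation and oxidation to 12. C3 is done first: its hydroxyl steers the reduction at C1, and consuming the ring A enone removes the doubly activated C4 methylene of 10 before any base is used.

**10 to 8 (C5–C6, ring B; key step).** The C5=C6 bond is cut back, through ketol 9, to the methyl ketone and the saturated ring carbonyl of triketone 8. This is the bond whose formation gives C15 a defined configuration. In 8 the quaternary carbon carries two carbonyl arms that differ only in the position of the ring C=C and exchange by tautomerism. A catalyst that selects one carbonyl position therefore selects the configuration, and the whole racemate can be drawn through one enantiomer.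

**8 to 1, 2 and 4.** The methyl ketone of 8 comes from hydration of the alkyne of 7. The ring C=C of 7 comes from dehydrogenation of dione 5, where only the ring CH2 groups are enolisable. Dione 5 comes from two C-alkylations of 1, first with 2 to give 3 and then with 4.

## Alternatives that were turned down

**Alternative 1:** The disconnection removes the C14 chain from C15 and the C9 chain from C8 of a preformed cyclopentenone. In the forward key step a functionalised alkyl cuprate adds to the β-carbon of a 3,4-disubstituted cyclopentenone, and the enolate is trapped by an azido aldehyde and eliminated to A1, the (E)-2-(3-azidopropylidene)cyclopentanone carrying the quaternary carbon and both ring A arms. In its favour, it is convergent: the quaternary carbon, both heteroatom chains and the exocyclic alkene arrive in one flask, and the late aldol, protection and elimination steps of the chosen route disappear. Against it: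
- The β-carbon is already fully substituted and carries an α-branched silyloxyallyl group, so the cuprate addition is hindered.
- The enone must be made beforehand as a single stereoisomer with two stereocentres.
- The elimination takes place in an open chain, where the chain should prefer to point toward the carbonyl and not toward the quaternary carbon as A1 requires.
- Ring A and its tertiary acetate still have to be made, by ring-closing metathesis and a face-selective hydration.

Alternative 1 is stronger on convergence. The chosen route offers a ring-enforced alkene geometry and one catalytic step that creates the absolute configuration from achiral materials.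

**Alternative 2:** The disconnection cuts ring A at C15–C1 and C5–C4. In the forward key step a chiral oxazaborolidinium Lewis acid activates a 2-substituted cyclopentenone toward a 1,1-dioxygenated diene, and acid work-up gives A2, the cis-fused tetrahydroindene-1,7-dione with the silyloxypropyl chain on the quaternary carbon. In its favour, it sets C15 and C5 together, with the cis fusion guaranteed by the suprafacial addition. It avoids both the hydrogenation and the labile skipped dienedione 10, and the chain oxygen is in place without a hydroboration. Against it:
- α-Substituted cyclopentenones are poor dienophiles.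
- The ring B ketone of A2 sits on the carbon bonded to the quaternary centre, which in the target is the alkylidene carbon C8. A 1,2-carbonyl transposition and a hindered olefination would be needed, with no enone to direct them.

Alternative 2 is stronger on the ring-fusion stereocentre. The chosen route offers the ketone at the correct ring B carbon and an enone that fixes the regiochemistry of the aldol.

**Alternative 3:** The disconnection cuts ring B at C7–C8. In the forward key step a cationic rhodium–bisphosphine catalyst inserts into the aldehyde C–H bond of a 5-alkynal and adds acyl and hydrogen syn across the alkyne, giving A3, the cis-fused (E)-alkylidenecyclopentanone diacetate with both chain ends in place. In its favour, the alkene geometry follows from the syn-addition mechanism, and the step comes late, with ring A complete and only the ring C closure and the change at nitrogen left. Against it: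
- The precursor needs a quaternary carbon bearing an alkynyl group and two different chains, in a defined relation to three other stereocentres of a cyclohexane. The difficult part of the target is therefore only moved upstream, with no evident catalytic entry.
- Decarbonylation of the acyl rhodium hydride and slow insertion of the neopentyl alkyne are further risks.

Alternative 3 is stronger on alkene geometry and on the end game. The chosen route offers an early catalytic construction of the quaternary stereocentre from three simple building blocks and a shorter overall path.

Key step: step 5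

Assumption: the sense of induction of the five-membered closure is taken to follow the established topology of the proline-catalysed Hajos–Parrish cyclisation (enamine anti to the carboxylic acid, acid-bound carbonyl attacked), which assigns 10 to D-proline; if the five-membered transition state inverts this sense, L-proline is used and nothing else changes.

## Route

Step 1
Reactants: 1 5-methylcyclohexane-1,3-dione; 2 propargyl bromide
Product: 3 5-methyl-2-(prop-2-yn-1-yl)cyclohexane-1,3-dione
Conditions: KOH (1.0 equiv), H2O, 25 to 50 °C; acidify
Reagents that add atoms: none
Why: C-alkylation of the 1,3-dione enolate; water solvates the enolate oxygens and so favours attack through carbon on the reactive propargylic halide, and the mono-alkylated product is isolated as its enol.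

Step 2
Reactants: 3 5-methyl-2-(prop-2-yn-1-yl)cyclohexane-1,3-dione; 4 allyl methyl carbonate
Product: 5 2-allyl-5-methyl-2-(prop-2-yn-1-yl)cyclohexane-1,3-dione (two achiral cis/trans isomers)
Conditions: Pd(PPh3)4 (2 mol%), THF, 25 °C
Reagents that add atoms: none
Why: Tsuji–Trost allylation: zerovalent palladium ionises the carbonate, the released methoxide deprotonates the acidic dione and the soft enolate attacks the allylpalladium cation at carbon, which builds the quaternary carbon without O-allylation; both isomers converge in step 3.

Step 3
Reactants: 5 2-allyl-5-methyl-2-(prop-2-yn-1-yl)cyclohexane-1,3-dione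
Product: 7 2-allyl-5-methyl-2-(prop-2-yn-1-yl)cyclohex-4-ene-1,3-dione (racemic), via 4-phenylselanyl dione 6 (not isolated)
Conditions: LiN(SiMe3)2 (1.05 equiv), THF, −78 °C; PhSeCl (1.0 equiv), −78 °C; then 30% H2O2, pyridine, CH2Cl2, 0 to 25 °C
Reagents that add atoms: none
Why: Enolate selenenylation followed by selenoxide syn-elimination; the ring CH2 groups are the only enolisable positions, the only β-hydrogen is on the methyl-bearing carbon, and the quaternary carbon forbids further oxidation to a phenol.

Step 4
Reactants: 7 2-allyl-5-methyl-2-(prop-2-yn-1-yl)cyclohex-4-ene-1,3-dione
Product: 8 2-allyl-5-methyl-2-(2-oxopropyl)cyclohex-4-ene-1,3-dione (racemate in fast tautomeric equilibrium; reacting R enantiomer drawn)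
Conditions: Ph3PAuCl (2 mol%), AgOTf (2 mol%), H2O (10 equiv), 1,4-dioxane, 50 °C
Reagents that add atoms: water, O
Why: Markovnikov hydration of the terminal alkyne by monovalent gold; the neighbouring ring carbonyl or enol oxygen can add first in the 5-exo-dig sense, which reinforces formation of the methyl ketone, and the alkene is inert.

Step 5
Reactants: 8 2-allyl-5-methyl-2-(2-oxopropyl)cyclohex-4-ene-1,3-dione
Product: 10 (R)-7a-allyl-5-methyl-4,7a-dihydro-1H-indene-2,7-dione, via cis-fused ketol 9 (not isolated)
Conditions: D-proline (30 mol%), DMSO, 25 °C; then p-TsOH·H2O (10 mol%), toluene, 50 °C, short contact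
Reagents that add atoms: none
Why: Proposed new method: D-proline condenses with the side-chain methyl ketone of 8 to the terminal enamine, whose CH2 carbon (future C6) adds to the saturated ring carbonyl (future C5) while the carboxylic acid hydrogen-bonds and protonates that carbonyl; hydrolysis gives ketol 9 and acid then removes water toward C6 to give the ring B enone of 10. The closest known reaction type is the proline-catalysed Hajos–Parrish desymmetrising aldol cyclisation of 2,2-disubstituted cyclic 1,3-diones; not shown before are the five-membered closure under enamine catalysis and a substrate that is chiral but racemises by tautomerism. Ring B closes in the 5-(enolendo)-exo-trig mode, because both enamine carbons end up inside the new ring; this is the strained mode through which every 1,4-diketone-to-cyclopentenone aldol condensation passes, and the exo carbonyl can tilt to reach the nucleophilic carbon. The one new stereocentre, the quaternary carbon C15, is set by the catalyst: with the enamine anti to the carboxylic acid only one of the two carbonyl positions flanking C15 can be attacked and protonated in the same transition state. Mapping this topology onto the Hajos–Parrish case, where L-proline gives the S enedione, shows that the arrangement of spectator group, side chain and attacked carbonyl needed here is the mirror image, hence D-proline. The step needs selection between the enantiomers of 8 and between the two carbonyl positions; both are secured by the substrate, since only a saturated carbonyl is electrophilic enough for the enamine and the enantiomer that offers it at the wrong position is returned to the racemate through the achiral cross-conjugated dienolate (loss of the doubly activated ring CH2 proton). The quaternary carbon prevents aromatisation, the methyl group on the enone β-carbon disfavours the competing Michael closure, and the five-membered ring can only be cis-fused, so the ketol hydroxyl and the allyl group end up cis.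

Step 6
Reactants: 10 (R)-7a-allyl-5-methyl-4,7a-dihydro-1H-indene-2,7-dione
Product: 12 (5S,7aR)-7a-allyl-5-hydroxy-5-methyl-4,5,6,7a-tetrahydro-1H-indene-2,7-dione (hydroxyl anti to allyl), via β-boryl ketone 11 (not isolated)
Conditions: B2pin2 (1.2 equiv), Cu(OAc)2 (5 mol%), 2,2′-bipyridine (6 mol%), H2O–THF, 25 °C; then 30% H2O2, pH 7 phosphate buffer, 0 °C
Reagents that add atoms: hydrogen peroxide, OO
Why: Copper-catalysed conjugate borylation followed by C–B oxidation with retention. Only the ring A enone has an accessible β-carbon (the ring B β-carbon is the neopentyl ring-fusion carbon), and the boryl–copper reagent should enter C3 anti to the pseudo-axial allyl group on C15, which puts the oxygen on the face opposite the C14 chain (C3 S). The base-free aqueous conditions spare the doubly allylic C4 methylene of 10.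

Step 7
Reactants: 12 (5S,7aR)-7a-allyl-5-hydroxy-5-methyl-4,5,6,7a-tetrahydro-1H-indene-2,7-dione
Product: 13 (5S,7S,7aR)-7a-allyl-5,7-dihydroxy-5-methyl-1,4,5,6,7,7a-hexahydro-2H-inden-2-one (both hydroxyls anti to allyl)
Conditions: Et2BOMe (1.1 equiv), THF–MeOH (4:1), −78 °C; NaBH4 (1.1 equiv), −78 °C; AcOH, then MeOH co-evaporation
Reagents that add atoms: none
Why: Narasaka–Prasad syn reduction: the axial C3 hydroxyl is converted to its diethylborinate, whose boron lies under C1 and activates the ketone from the lower face, so borohydride should enter from the upper face and the new hydroxyl comes out cis to the C3 hydroxyl (C1 S), first as the cyclic boronate of the 1,3-diaxial diol. At −78 °C only the boron-activated saturated ketone is reduced and the ring B enone is left.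

Step 8
Reactants: 13 (5S,7S,7aR)-7a-allyl-5,7-dihydroxy-5-methyl-1,4,5,6,7,7a-hexahydro-2H-inden-2-one
Product: 14 (5S,7S,7aR)-7a-allyl-5-methyl-2-oxo-2,4,5,6,7,7a-hexahydro-1H-indene-5,7-diyl diacetate
Conditions: Ac2O (6 equiv), Et3N, DMAP (1 equiv), CH2Cl2, 40 °C
Reagents that add atoms: acetic anhydride, CC(=O)OC(C)=O
Why: DMAP-catalysed acylation under forcing conditions esterifies the tertiary hydroxyl as well as the secondary one; no stereocentre is touched.

Step 9
Reactants: 14 (5S,7S,7aR)-7a-allyl-5-methyl-2-oxo-2,4,5,6,7,7a-hexahydro-1H-indene-5,7-diyl diacetate; 15 3-(tert-butyldimethylsilyloxy)propanal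
Product: 16 aldol adduct (14 bearing a 3-(tert-butyldimethylsilyloxy)-1-hydroxypropyl group on C8; epimer mixture at C8 and C9)
Conditions: Bu2BOTf (1.2 equiv), i-Pr2NEt (1.5 equiv), CH2Cl2, −78 to 0 °C; 15, −78 °C; then pH 7 buffer, MeOH, 30% H2O2, 0 °C
Reagents that add atoms: none
Why: Boron-mediated aldol addition: soft enolisation of the enone takes place at its only α′ position, C8, to give the cross-conjugated boron dienolate, and the acetates are not enolised under these conditions. The two new stereocentres are of no consequence, since C8 and C9 both become sp2 in step 18, and the epimers are carried on together.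

Step 10
Reactants: 16 aldol adduct
Product: 17 bis-silyl ether (16 with the C9 hydroxyl as its tert-butyldimethylsilyl ether)
Conditions: t-BuMe2SiOTf (1.3 equiv), 2,6-lutidine, CH2Cl2, −78 to 0 °C
Reagents that add atoms: tert-butyldimethylsilyl triflate, CC(C)(C)[Si](C)(C)OS(=O)(=O)C(F)(F)F
Why: Silylation of the secondary hydroxyl blocks retro-aldol cleavage, premature dehydration and a competing Mitsunobu reaction at C9 in the steps that follow.

Step 11
Reactants: 17 bis-silyl ether
Product: 19 primary alcohol (17 in which allyl has become 3-hydroxypropyl), via catechol boronate 18 (not isolated)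
Conditions: catecholborane (1.3 equiv), RhCl(PPh3)3 (2 mol%), THF, 0 to 25 °C; then 30% H2O2, aq. NaHCO3, 0 to 25 °C
Reagents that add atoms: hydrogen peroxide, OO
Why: Rhodium-catalysed hydroboration is selective for the terminal alkene in the presence of ketones and places boron on the terminal carbon; mild peroxide oxidation gives the primary alcohol at C12, and the trisubstituted s-trans enone should not react.

Step 12
Reactants: 19 primary alcohol
Product: 20 cis-fused hydrindanone (19 with the ring B C=C saturated; C5 hydrogen cis to the C14 chain)
Conditions: H2 (1 atm), 10% Pd/C, EtOAc, 25 °C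
Reagents that add atoms: none
Why: Heterogeneous hydrogenation of the enone C=C; hydrogen should reach C5 from the face of the C14 chain, because the opposite face is screened by the two axial acetoxy groups of ring A (1,3-diaxial to C5) and because angularly substituted hydrindenones take up hydrogen to give the cis ring fusion, which sets C5 (S). Nitrogen is introduced only after this step because a nitroarene would be reduced.

Step 13
Reactants: 20 cis-fused hydrindanone; 21 2-nitrobenzenesulfonamide
Product: 22 sulfonamide (20 with the C12 hydroxyl replaced by NH–SO2C6H4-2-NO2)
Conditions: 21 (3 equiv), PPh3 (1.3 equiv), DIAD (1.3 equiv), THF, 0 to 25 °C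
Reagents that add atoms: none
Why: Mitsunobu N-alkylation of the acidic sulfonamide by the only free, primary alcohol; the excess of 21 suppresses double alkylation.

Step 14
Reactants: 22 sulfonamide
Product: 23 hydroxy sulfonamide (22 with the primary silyl ether at C11 cleaved; C9 silyl ether kept)
Conditions: HF·pyridine, pyridine, THF, 0 °C
Reagents that add atoms: none
Why: Under buffered HF·pyridine a primary silyl ether is cleaved much faster than the hindered secondary one, so only the C11 alcohol is set free.

Step 15
Reactants: 23 hydroxy sulfonamide
Product: 24 N-(2-nitrophenylsulfonyl) azonane (ring C closed; C9 silyl ether)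
Conditions: PPh3 (2 equiv), DIAD (2 equiv), toluene–THF, 0.005 M, slow addition, 25 °C
Reagents that add atoms: none
Why: Intramolecular Fukuyama–Mitsunobu alkylation closes the nine-membered ring by N–C11 bond formation; the sulfonamide is acidic enough for the betaine and its geometry at nitrogen eases medium-ring closure, a known way to azonanes fused to hydrindanones. The neutral conditions spare the β-silyloxy ketone.

Step 16
Reactants: 24 N-(2-nitrophenylsulfonyl) azonane
Product: 26 N-formyl azonane (C9 silyl ether), via secondary amine 25 (not isolated)
Conditions: PhSH (1.5 equiv), K2CO3 (3 equiv), MeCN, 25 °C; then preformed acetic formic anhydride (5 equiv), 0 °C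
Reagents that add atoms: acetic formic anhydride, CC(=O)OC=O
Why: Thiolate ipso-substitution on the nitroarene (Meisenheimer adduct) releases SO2 and the secondary amine, which the mixed anhydride acylates at its formyl carbon in the same flask; immediate formylation keeps the amine from adding across the ring to the C7 ketone.

Step 17
Reactants: 26 N-formyl azonane
Product: 27 N-formyl β-hydroxy ketone (26 with the C9 hydroxyl free)
Conditions: HF·pyridine (excess), THF, 25 °C
Reagents that add atoms: none
Why: Acidic fluoride cleaves the remaining silyl ether without base, so the β-hydroxy ketone does not undergo retro-aldol opening of ring C; the acetates and the formamide are stable.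

Step 18
Reactants: 27 N-formyl β-hydroxy ketone
Product: 29 target CNP0137427.1, via C9 mesylate 28 (not isolated)
Conditions: MsCl (1.5 equiv), Et3N, CH2Cl2, 0 °C; then DBU (3 equiv), 25 °C
Reagents that add atoms: none
Why: Mesylation and E1cB elimination through the C7 enolate; C9 is tied back to C15 by ring C, so the alkene should form with C10 cis to C15 (cis inside the nine-membered ring), which is the E enone of the target. Both C8/C9 epimers converge.

## Compound list

1 | 5-methylcyclohexane-1,3-dione | CC1CC(=O)CC(=O)C1 | starting material
2 | propargyl bromide (3-bromoprop-1-yne) | C#CCBr | starting material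
3 | 5-methyl-2-(prop-2-yn-1-yl)cyclohexane-1,3-dione | CC1CC(=O)C(CC#C)C(=O)C1 | intermediate
4 | allyl methyl carbonate | C=CCOC(=O)OC | starting material
5 | 2-allyl-5-methyl-2-(prop-2-yn-1-yl)cyclohexane-1,3-dione (cis/trans mixture, both achiral) | C=CCC1(CC#C)C(=O)CC(C)CC1=O | intermediate
6 | 2-allyl-5-methyl-4-(phenylselanyl)-2-(prop-2-yn-1-yl)cyclohexane-1,3-dione (racemic diastereomer mixture; not isolated) | C=CCC1(CC#C)C(=O)CC(C)C([Se]c2ccccc2)C1=O | intermediate
7 | 2-allyl-5-methyl-2-(prop-2-yn-1-yl)cyclohex-4-ene-1,3-dione (racemic) | C=CCC1(CC#C)C(=O)C=C(C)CC1=O | intermediate
8 | 2-allyl-5-methyl-2-(2-oxopropyl)cyclohex-4-ene-1,3-dione (racemate in tautomeric equilibrium; reacting R enantiomer drawn) | C=CC[C@]1(CC(C)=O)C(=O)C=C(C)CC1=O | intermediate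
9 | cis-fused ketol, 7a-allyl-3a-hydroxy-5-methyl-3,3a,4,7a-tetrahydro-1H-indene-2,7-dione, hydroxyl cis to allyl (not isolated) | C=CC[C@@]12CC(=O)C[C@]1(O)CC(C)=CC2=O | intermediate
10 | (R)-7a-allyl-5-methyl-4,7a-dihydro-1H-indene-2,7-dione | C=CC[C@@]12CC(=O)C=C1CC(C)=CC2=O | intermediate
11 | β-boryl ketone, 12 with a 4,4,5,5-tetramethyl-1,3,2-dioxaborolan-2-yl group in place of the hydroxyl, boron anti to allyl (not isolated) | O=C1C[C@@](C)(B2OC(C)(C)C(C)(C)O2)CC2=CC(=O)C[C@]21CC=C | intermediate
12 | (5S,7aR)-7a-allyl-5-hydroxy-5-methyl-4,5,6,7a-tetrahydro-1H-indene-2,7-dione, hydroxyl anti to allyl | O=C1C[C@@](C)(O)CC2=CC(=O)C[C@]21CC=C | intermediate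
13 | (5S,7S,7aR)-7a-allyl-5,7-dihydroxy-5-methyl-1,4,5,6,7,7a-hexahydro-2H-inden-2-one, both hydroxyls anti to allyl | O[C@H]1C[C@@](C)(O)CC2=CC(=O)C[C@]21CC=C | intermediate
14 | (5S,7S,7aR)-7a-allyl-5-methyl-2-oxo-2,4,5,6,7,7a-hexahydro-1H-indene-5,7-diyl diacetate | CC(=O)O[C@H]1C[C@@](C)(OC(C)=O)CC2=CC(=O)C[C@]21CC=C | intermediate
15 | 3-(tert-butyldimethylsilyloxy)propanal | O=CCCO[Si](C)(C)C(C)(C)C | starting material
16 | aldol adduct, 14 bearing a 3-(tert-butyldimethylsilyloxy)-1-hydroxypropyl group on C8 (the CH2 between ketone and quaternary carbon); epimers at C8 and C9 | CC(=O)O[C@H]1C[C@@](C)(OC(C)=O)CC2=CC(=O)C(C(O)CCO[Si](C)(C)C(C)(C)C)[C@]21CC=C | intermediate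
17 | bis-silyl ether, 16 with the C9 hydroxyl as tert-butyldimethylsilyl ether | CC(=O)O[C@H]1C[C@@](C)(OC(C)=O)CC2=CC(=O)C(C(CCO[Si](C)(C)C(C)(C)C)O[Si](C)(C)C(C)(C)C)[C@]21CC=C | intermediate
18 | catechol boronate, 17 with allyl converted to 3-(1,3,2-benzodioxaborol-2-yl)propyl (not isolated) | CC(=O)O[C@H]1C[C@@](C)(OC(C)=O)CC2=CC(=O)C(C(CCO[Si](C)(C)C(C)(C)C)O[Si](C)(C)C(C)(C)C)[C@]21CCCB1Oc2ccccc2O1 | intermediate
19 | primary alcohol, 17 with 3-hydroxypropyl in place of allyl | CC(=O)O[C@H]1C[C@@](C)(OC(C)=O)CC2=CC(=O)C(C(CCO[Si](C)(C)C(C)(C)C)O[Si](C)(C)C(C)(C)C)[C@]21CCCO | intermediate
20 | cis-fused hydrindanone, 19 with the ring B C=C saturated, C5 hydrogen cis to the 3-hydroxypropyl chain (C5 S) | CC(=O)O[C@H]1C[C@@](C)(OC(C)=O)C[C@H]2CC(=O)C(C(CCO[Si](C)(C)C(C)(C)C)O[Si](C)(C)C(C)(C)C)[C@]21CCCO | intermediate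
21 | 2-nitrobenzenesulfonamide | NS(=O)(=O)c1ccccc1[N+](=O)[O-] | starting material
22 | sulfonamide, 20 with 3-(2-nitrophenylsulfonylamino)propyl in place of 3-hydroxypropyl | CC(=O)O[C@H]1C[C@@](C)(OC(C)=O)C[C@H]2CC(=O)C(C(CCO[Si](C)(C)C(C)(C)C)O[Si](C)(C)C(C)(C)C)[C@]21CCCNS(=O)(=O)c1ccccc1[N+](=O)[O-] | intermediate
23 | hydroxy sulfonamide, 22 with the C11 hydroxyl free and the C9 silyl ether kept | CC(=O)O[C@H]1C[C@@](C)(OC(C)=O)C[C@H]2CC(=O)C(C(CCO)O[Si](C)(C)C(C)(C)C)[C@]21CCCNS(=O)(=O)c1ccccc1[N+](=O)[O-] | intermediate
24 | N-(2-nitrophenylsulfonyl) azonane, tricycle with ring C closed at N–C11, C9 tert-butyldimethylsilyl ether | CC(=O)O[C@H]1C[C@@](C)(OC(C)=O)C[C@H]2CC(=O)C3C(O[Si](C)(C)C(C)(C)C)CCN(S(=O)(=O)c4ccccc4[N+](=O)[O-])CCC[C@@]321 | intermediate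
25 | secondary amine, 24 without the sulfonyl group (not isolated) | CC(=O)O[C@H]1C[C@@](C)(OC(C)=O)C[C@H]2CC(=O)C3C(O[Si](C)(C)C(C)(C)C)CCNCCC[C@@]321 | intermediate
26 | N-formyl azonane, C9 tert-butyldimethylsilyl ether | CC(=O)O[C@H]1C[C@@](C)(OC(C)=O)C[C@H]2CC(=O)C3C(O[Si](C)(C)C(C)(C)C)CCN(C=O)CCC[C@@]321 | intermediate
27 | N-formyl β-hydroxy ketone, 26 with the C9 hydroxyl free | CC(=O)O[C@H]1C[C@@](C)(OC(C)=O)C[C@H]2CC(=O)C3C(O)CCN(C=O)CCC[C@@]321 | intermediate
28 | C9 methanesulfonate of 27 (not isolated) | CC(=O)O[C@H]1C[C@@](C)(OC(C)=O)C[C@H]2CC(=O)C3C(OS(C)(=O)=O)CCN(C=O)CCC[C@@]321 | intermediate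
29 | CNP0137427.1, the (E)-enone N-formyl azonane fused to the cis-hydrindanone diacetate (C1 S, C3 S, C5 S, C15 S in the numbering of the analysis) | CC(=O)O[C@H]1C[C@@](C)(OC(C)=O)C[C@H]2CC(=O)/C3=C/CCN(C=O)CCC[C@@]321 | target

## Step count and least certain steps

Total step count: 18. Longest linear sequence: 18 steps (1 to 29); compounds 2, 4, 15 and 21 are commercial.

**Step 5 (key step).** Several processes may defeat it:
- The strained 5-(enolendo) enamine closure may be slower than the uncatalysed aldol, which would erode the enantioselectivity.
- The catalyst may be tied up as a vinylogous amide by condensation with the ring dicarbonyl unit.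
- The electrophilic carbonyl may be largely enolised.
- The acid used for dehydration may move the double bonds of the skipped dienedione into conjugation.

Fallback, from 8 back to 12: pyrrolidine and AcOH in toluene at 50 °C effect the same aldol condensation without induction and give the racemic enedione F1. The stereocentre is then sorted in the borylation by using a chiral catalyst (Cu(OH)2, a C2-symmetric 2,2′-bipyridine diol ligand, AcOH, B2pin2, H2O; then buffered H2O2), a known asymmetric conjugate borylation of β,β-disubstituted cyclic enones. The catalyst fixes the configuration at C3, so the R enantiomer of F1 gives 11 and then 12, while the S enantiomer gives the C15-epimeric boronate F2 and, after oxidation, the C15-epimeric hydroxy ketone F3, a diastereomer of 12 that is removed by chromatography. Half of the material is lost.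

**Step 6.** Boron may be delivered to the ring B enone or to the wrong face of C3 (1,4-induction across an almost flat ring), and 10 may isomerise before it reacts. Fallback, from 10 back to 12: Weitz–Scheffer epoxidation (30% H2O2, cat. NaOH, MeOH, 0 °C) of the more accessible ring A enone anti to the allyl group gives the epoxy ketone F4. Reductive opening of its Cα–O bond with the selenoborate made from PhSeSePh and NaBH4 (EtOH, AcOH, 0 °C) gives 12.

**Step 7.** Hydride may arrive from the lower face, by intramolecular delivery from boron or by attack anti to the axial C14 chain, which would give the trans diol. Fallback, from 12 back to 13: the tertiary hydroxyl is silylated (Et3SiOTf, 2,6-lutidine, CH2Cl2, −78 °C) to the triethylsilyl ether F5, whose axial silyloxy group closes the lower face. The bulky hydride K[BH(sec-Bu)3] (THF, −78 °C) then attacks equatorially from the upper face, as it does on 4,4-disubstituted 3-keto terpenoids, to give the silyl ether alcohol F6. HF·pyridine removes the silyl group and returns 13.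

**Step 9.** Enolisation at the neopentyl C8 may be slow, or deprotonation may occur at the γ-carbon C4, so that the aldehyde adds at the wrong carbon or not at all. Fallback, from 14 back to 16: t-BuMe2SiOTf and Et3N (CH2Cl2, 0 °C) give the cross-conjugated silyl dienol ether F7, which can be purified and its regiochemistry checked. A Mukaiyama aldol addition to 15 (BF3·OEt2, CH2Cl2, −78 °C) then gives 16.

**Step 15.** Intermolecular alkylation may outrun closure of the nine-membered ring and give oligomers. Fallback, from 23 back to 24: the alcohol is converted (I2, PPh3, imidazole, CH2Cl2, 0 °C) to the iodide F8, and the sulfonamide anion is alkylated intramolecularly (Cs2CO3, MeCN, 0.002 M, 50 °C), so that a large cation templates the closure in place of the phosphonium activation.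

## Further compounds

F1 | step 5 | racemic 7a-allyl-5-methyl-4,7a-dihydro-1H-indene-2,7-dione | C=CCC12CC(=O)C=C1CC(C)=CC2=O
F2 | step 5 | C15-epimeric β-boryl ketone (C15 epimer of 11) | O=C1C[C@@](C)(B2OC(C)(C)C(C)(C)O2)CC2=CC(=O)C[C@@]21CC=C
F3 | step 5 | C15-epimeric hydroxy ketone (C15 epimer of 12) | O=C1C[C@@](C)(O)CC2=CC(=O)C[C@@]21CC=C
F4 | step 6 | epoxy ketone, ring A 2,3-epoxide of 10 anti to allyl | O=C1[C@H]2O[C@@]2(C)CC2=CC(=O)C[C@]21CC=C
F5 | step 7 | triethylsilyl ether of 12 | O=C1C[C@@](C)(O[Si](CC)(CC)CC)CC2=CC(=O)C[C@]21CC=C
F6 | step 7 | silyl ether alcohol, 13 with the tertiary hydroxyl as triethylsilyl ether | O[C@H]1C[C@@](C)(O[Si](CC)(CC)CC)CC2=CC(=O)C[C@]21CC=C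
F7 | step 9 | cross-conjugated tert-butyldimethylsilyl dienol ether of 14 | CC(=O)O[C@H]1C[C@@](C)(OC(C)=O)CC2=CC(O[Si](C)(C)C(C)(C)C)=C[C@]21CC=C
F8 | step 15 | iodide, 23 with iodine in place of the C11 hydroxyl | CC(=O)O[C@H]1C[C@@](C)(OC(C)=O)C[C@H]2CC(=O)C(C(CCI)O[Si](C)(C)C(C)(C)C)[C@]21CCCNS(=O)(=O)c1ccccc1[N+](=O)[O-]
A1 | alternative 1 | (E)-2-(3-azidopropylidene)cyclopentanone with the quaternary β-carbon bearing a 3-(tert-butyldimethylsilyloxy)propyl chain and a 1-(tert-butyldimethylsilyloxy)allyl group, and a 2-methylallyl group on the next ring carbon | C=C(C)C[C@H]1CC(=O)/C(=C/CCN=[N+]=[N-])[C@@]1(CCCO[Si](C)(C)C(C)(C)C)[C@H](C=C)O[Si](C)(C)C(C)(C)C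
A2 | alternative 2 | cis-fused 7a-[3-(tert-butyldimethylsilyloxy)propyl]-5-methyl-3,3a,4,7a-tetrahydro-2H-indene-1,7-dione | O=C1CC[C@@H]2CC(C)=CC(=O)[C@]12CCCO[Si](C)(C)C(C)(C)C
A3 | alternative 3 | cis-fused bicyclic (E)-alkylidenecyclopentanone diacetate with a 3-(tert-butyldimethylsilyloxy)propylidene group and a 3-(2-nitrophenylsulfonylamino)propyl chain | CC(=O)O[C@H]1C[C@@](C)(OC(C)=O)C[C@H]2CC(=O)/C(=C/CCO[Si](C)(C)C(C)(C)C)[C@]21CCCNS(=O)(=O)c1ccccc1[N+](=O)[O-]
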